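5.60 % of the charge is missing from target plus side product at 6.00 min in the blue run. Call this remainder u, the gap in the mass balance, and treat it as a small correction to the two large readings.

| setting | blue | flask |
|---|---|---|
| starting material | 2.9 M | 2.9 M |
| remark | the very flask that is asked about, followed so far |  |
| time |  | 12 min |

blue run (percent of the starting material charged)

| time / min | target / % | side product / % |
|---|---|---|
| 0.417 | 26.6 | 2.1 |
| 1.33 | 47.8 | 17.4 |
| 2.00 | 54.1 | 25.0 |
| 3.00 | 55.2 | 32.1 |
| 5.00 | 56.7 | 37.2 |
| 6.00 | 56.5 | 37.9 |

(each reading ± 0.5 percentage points)

1. share of target in target plus side product at 4.0 s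
2. share of target in target plus side product at 12 min
3. which of target and side product there is more of at 12 min

Turn the question round. For the side product to lead at 12 min, you need the target to fall, or u to exceed the target's lead L, and in the blue run at 6.00 min L reads 19 percentage points, so u is about a third of it. The target readings at 5.00 min and 6.00 min differ by 0.2 points, against a scatter of 0.5 points.

My reckoning holds the target there and moves u alone. Put the whole of u on the side product and the share, the selectivity, is 56.5 %; put none of it there and the share is 59.9 %.

The forecast gives 98.3 % (96.5 % to 99.6 %) at 4.0 s, 58.5 % (56.5 % to 59.6 %) at 12 min, and target ahead, reading the target thus: “it is a stable end product and is not feeding the side product”. Its top end stands a little below mine.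

The flask gives 98.3 % at 4.0 s, 59.5 % at 12 min, and target ahead, 56.5 % against 38.4 %.

    starting material ⇌ intermediate B (K = 0.360, k = 0.0500 /s)
    intermediate B ⇌ intermediate D (K = 0.110, k = 0.0180 /s)
    starting material → intermediate A (k = 0.0320 /s)
    intermediate D → decomposed reagent (k = 0.0630 /s)
    intermediate A → target (k = 1.00 /s)
    intermediate C → side product (k = 0.0140 /s)
    intermediate A → intermediate C (k = 0.680 /s)

Reckoned at 12.0 min, u in this flask is 5.16 %, and 5.15 % of decomposed reagent stands there at 12.0 min. The neighbour charged with 1.7 M ends with 56.5 % target and 38.4 % side product, so its u is 5.16 %, less than its lead of 18 points, and its share is 59.5 %.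

All runs were computed with made-up constants; the scatter is artificial.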